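**Assumption:** the target SMILES has no stereocentre and no stereogenic double bond, so the compound is achiral and no stereocontrol is needed; the route only has to fix the regiochemistry (OMe at C8, OH at C5 and C7).

**Retrosynthetic overview**
1. The 5-OH is disconnected to a C5–H bond: it is installed last by C4-carbonyl-directed, Ru-catalysed C–H hydroxylation of a 5-deoxyflavone, so no phloroglucinol-type A ring and no chalcone or Baker–Venkataraman sequence is needed.
2. The pyranone (C ring) is made in one flask by thermal Mentzer condensation of symmetric 2-methoxyresorcinol with a commercial aroylacetate: C4–C4a bond first (C-acylation), then O1–C2 (cyclodehydration).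
3. The symmetry of 2-methoxyresorcinol fixes OMe at C8; the peri relationship of C5–H to the C4 carbonyl fixes the site of oxidation.
4. Ring order: A and B rings are bought intact, the C ring is formed in step 1, and the A-ring oxygenation is completed in step 3.

**Step 1**
Reactants: 1 2-methoxybenzene-1,3-diol (2-methoxyresorcinol); 2 ethyl 3-oxo-3-(3,4,5-trimethoxyphenyl)propanoate
Product: 4 7-hydroxy-8-methoxy-2-(3,4,5-trimethoxyphenyl)-4H-chromen-4-one, via o-hydroxyaryl diketone 3 (not isolated)
Conditions: 2 (1.5 equiv), neat melt, 240 °C, N2 sweep (−EtOH, −H2O), 2 h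
Reagents that add atoms: none
Why: Mentzer pyrone synthesis (thermal, acid-free chromone condensation, as used for 7-hydroxy- and 7,8-dihydroxyflavones): the β-keto ester C-acylates the symmetric resorcinol ortho to OH (C4 = C6, so only one regioisomer can form) and the o-hydroxyaryl 1,3-diketone cyclodehydrates through the OH next to OMe, which places OMe at C8; no stereocentre is formed.

**Step 2**
Reactants: 4 7-hydroxy-8-methoxy-2-(3,4,5-trimethoxyphenyl)-4H-chromen-4-one
Product: 5 8-methoxy-4-oxo-2-(3,4,5-trimethoxyphenyl)-4H-chromen-7-yl acetate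
Conditions: Ac2O (1.5 equiv), pyridine, DMAP (cat.), CH2Cl2, rt
Reagents that add atoms: acetic anhydride, CC(=O)OC(C)=O
Why: DMAP-catalysed O-acylation of the only free phenol masks it as an electron-poorer ester that is not oxidised to a quinone by the hypervalent iodine oxidant of step 3; no stereocentre is involved.

**Step 3**
Reactants: 5 8-methoxy-4-oxo-2-(3,4,5-trimethoxyphenyl)-4H-chromen-7-yl acetate
Product: 8 5,7-dihydroxy-8-methoxy-2-(3,4,5-trimethoxyphenyl)-4H-chromen-4-one (3',4',5'-trimethoxywogonin), via 5-O-trifluoroacetyl 7-O-acetyl flavone 6 (not isolated), via 7-O-acetyl flavone 7 (not isolated)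
Conditions: [RuCl2(p-cymene)]2 (5 mol %), PhI(OCOCF3)2 (1.5 equiv), TFA/TFAA (3:1), 80 °C; aq. Na2S2O3/NaHCO3 wash; crude, then HCl (cat.), MeOH, 50 °C
Reagents that add atoms: [bis(trifluoroacetoxy)iodo]benzene (PIFA), O=C(OI(OC(=O)C(F)(F)F)c1ccccc1)C(F)(F)F
Why: Ketone-directed Ru(II)-catalysed ortho C–H hydroxylation (a known reaction type for the C5 position of flavones): the C4 carbonyl delivers Ru to the peri C5–H through a five-membered ruthenacycle (C5 is also para to the 8-OMe donor), PIFA oxidises the metal and C–O reductive elimination gives aryl trifluoroacetate 6, which is protected from over-oxidation until the aqueous wash hydrolyses it to 7 and acid methanolysis removes the acetate; no stereocentre is created.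

**Compound list**
1 | 2-methoxybenzene-1,3-diol (2-methoxyresorcinol) | COc1c(O)cccc1O | starting material
2 | ethyl 3-oxo-3-(3,4,5-trimethoxyphenyl)propanoate (ethyl 3,4,5-trimethoxybenzoylacetate) | CCOC(=O)CC(=O)c1cc(OC)c(OC)c(OC)c1 | starting material
3 | 1-(2,4-dihydroxy-3-methoxyphenyl)-3-(3,4,5-trimethoxyphenyl)propane-1,3-dione | COc1cc(C(=O)CC(=O)c2ccc(O)c(OC)c2O)cc(OC)c1OC | intermediate (not isolated)
4 | 7-hydroxy-8-methoxy-2-(3,4,5-trimethoxyphenyl)-4H-chromen-4-one | COc1cc(-c2cc(=O)c3ccc(O)c(OC)c3o2)cc(OC)c1OC | intermediate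
5 | 8-methoxy-4-oxo-2-(3,4,5-trimethoxyphenyl)-4H-chromen-7-yl acetate | COc1cc(-c2cc(=O)c3ccc(OC(C)=O)c(OC)c3o2)cc(OC)c1OC | intermediate
6 | 7-acetoxy-8-methoxy-4-oxo-2-(3,4,5-trimethoxyphenyl)-4H-chromen-5-yl trifluoroacetate | COc1cc(-c2cc(=O)c3c(OC(=O)C(F)(F)F)cc(OC(C)=O)c(OC)c3o2)cc(OC)c1OC | intermediate (not isolated)
7 | 5-hydroxy-8-methoxy-4-oxo-2-(3,4,5-trimethoxyphenyl)-4H-chromen-7-yl acetate | COc1cc(-c2cc(=O)c3c(O)cc(OC(C)=O)c(OC)c3o2)cc(OC)c1OC | intermediate (not isolated)
8 | 5,7-dihydroxy-8-methoxy-2-(3,4,5-trimethoxyphenyl)-4H-chromen-4-one (3',4',5'-trimethoxywogonin) | COc1cc(-c2cc(=O)c3c(O)cc(O)c(OC)c3o2)cc(OC)c1OC | target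

**Total step count:** 3. **Longest linear sequence:** 3 steps (from 1 or 2).

**Steps most likely to fail, with fallbacks**

1. Step 3 (most risky). PIFA in TFA may oxidise the electron-rich 3,4,5-trimethoxyphenyl ring, or the 8-methoxy-5-oxy A ring may go on to a 5,8-quinone, before directed hydroxylation is complete. The fallback abandons C5–H oxidation and instead carries the 5-oxygen from the start, introducing the 8-OMe late. It sets out from 2 and comes back to the route at 8. Compound 2 is condensed with commercial phloroglucinol in the same neat melt at 240 °C (symmetric phenol, well-precedented Mentzer substrate) to give 5,7-dihydroxy-2-(3,4,5-trimethoxyphenyl)-4H-chromen-4-one F4. Exhaustive benzylation (BnBr, K2CO3, KI, DMF, 80 °C) gives 5,7-bis(benzyloxy)-2-(3,4,5-trimethoxyphenyl)-4H-chromen-4-one F5. Electrophilic iodination (NIS, cat. TFA, MeCN, rt), which in 5,7-dialkoxyflavones goes to C8, gives 5,7-bis(benzyloxy)-8-iodo-2-(3,4,5-trimethoxyphenyl)-4H-chromen-4-one F6. Ullmann-type methoxylation (NaOMe, CuI cat., MeOH/DMF, 110 °C) gives 5,7-bis(benzyloxy)-8-methoxy-2-(3,4,5-trimethoxyphenyl)-4H-chromen-4-one F7. Hydrogenolysis (H2 1 atm, Pd/C, EtOAc/MeOH) then gives 8.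

2. Step 1. With a resorcinol that is less activated than phloroglucinol, the melt may give low conversion, tar, or the Pechmann-type 4-arylcoumarin. The fallback replaces the one-flask thermal condensation by a stepwise enolate aroylation. It sets out from 1 and comes back to the route at 3, which is now isolated. Compound 1 is C-acetylated (AcOH, BF3·OEt2, 90 °C; the symmetric substrate gives one isomer) to 2,4-dihydroxy-3-methoxyacetophenone F1. F1 is converted into its lithium polyanion (LiHMDS 4 equiv, THF, −78 °C) and C-aroylated with commercial 3,4,5-trimethoxybenzoyl chloride to give diketone 3 directly, without O-protection. Cyclodehydration (cat. H2SO4, AcOH, 95 °C) then gives 4.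

3. Step 2. The acylation itself is safe; the risk is that the acetate is exchanged or partly lost in hot TFA/TFAA, giving mixed esters and an ill-defined substrate for step 3. The fallback drops the isolated protecting group in favour of transient in-flask protection. It sets out from 4 and comes back to the route at 8. Compound 4 is dissolved directly in TFA/TFAA, where the phenol is converted into 8-methoxy-4-oxo-2-(3,4,5-trimethoxyphenyl)-4H-chromen-7-yl trifluoroacetate F2. The same Ru/PIFA hydroxylation then gives 8-methoxy-4-oxo-2-(3,4,5-trimethoxyphenyl)-4H-chromene-5,7-diyl bis(trifluoroacetate) F3. Both esters are hydrolysed by the aqueous Na2S2O3/NaHCO3 work-up to give 8.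

**Further compounds**
F1 | step 1 | 2,4-dihydroxy-3-methoxyacetophenone | CC(=O)c1ccc(O)c(OC)c1O
F2 | step 2 | 8-methoxy-4-oxo-2-(3,4,5-trimethoxyphenyl)-4H-chromen-7-yl trifluoroacetate | COc1cc(-c2cc(=O)c3ccc(OC(=O)C(F)(F)F)c(OC)c3o2)cc(OC)c1OC
F3 | step 2 | 8-methoxy-4-oxo-2-(3,4,5-trimethoxyphenyl)-4H-chromene-5,7-diyl bis(trifluoroacetate) | COc1cc(-c2cc(=O)c3c(OC(=O)C(F)(F)F)cc(OC(=O)C(F)(F)F)c(OC)c3o2)cc(OC)c1OC
F4 | step 3 | 5,7-dihydroxy-2-(3,4,5-trimethoxyphenyl)-4H-chromen-4-one | COc1cc(-c2cc(=O)c3c(O)cc(O)cc3o2)cc(OC)c1OC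
F5 | step 3 | 5,7-bis(benzyloxy)-2-(3,4,5-trimethoxyphenyl)-4H-chromen-4-one | COc1cc(-c2cc(=O)c3c(OCc4ccccc4)cc(OCc4ccccc4)cc3o2)cc(OC)c1OC
F6 | step 3 | 5,7-bis(benzyloxy)-8-iodo-2-(3,4,5-trimethoxyphenyl)-4H-chromen-4-one | COc1cc(-c2cc(=O)c3c(OCc4ccccc4)cc(OCc4ccccc4)c(I)c3o2)cc(OC)c1OC
F7 | step 3 | 5,7-bis(benzyloxy)-8-methoxy-2-(3,4,5-trimethoxyphenyl)-4H-chromen-4-one | COc1cc(-c2cc(=O)c3c(OCc4ccccc4)cc(OCc4ccccc4)c(OC)c3o2)cc(OC)c1OC
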